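Amounts first: a late reading of target in a flask is a share of a charge, so I ask how much has passed through to product and how that product is split.

| flask | starting material | coupling partner | free catalyst | second catalyst | temperature | remark | time |
|---|---|---|---|---|---|---|---|
| birch | 0.10 M | 1 equiv | 0.18 mol% | 14 mol% | 25 °C | the very flask that is asked about, followed so far |  |
| cedar | 0.10 M | 1 equiv | 0.18 mol% | 28 mol% | 10 °C | run made earlier |  |
| flask | 0.10 M | 1.00 equiv | 0.18 mol% | 14 mol% | 25 °C |  | 3.0 d |

| run | time / h | target / % |
|---|---|---|
| birch | 6.00 | 21.0 |
| birch | 12.0 | 14.2 |
| birch | 30.0 | 12.0 |
| birch | 72.0 | 13.1 |
| cedar | 1.33 | 10.4 |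
| cedar | 3.00 | 27.2 |
| cedar | 4.00 | 33.8 |
| cedar | 6.00 | 36.8 |

(readings scatter by 0.5 percentage points)

- east: change nothing and wait 6.0 d more
- north-west: at 3.0 d add free catalyst, 100% of the amount charged, then wait 6.0 d
- north: at 3.0 d add coupling partner, 50.0% of the amount charged, then wait 6.0 d
- south-west: at 3.0 d raise the temperature by 25 K, then wait 6.0 d

- target, in percent of the starting material first charged, at 3.0 d
- what to do for the largest gain in target; "none" if nothing gains more than 2 percentage points (east / north-west / north / south-west / none)
- target present, in percent of the starting material first charged, after east
- target present, in percent of the starting material first charged, after north-west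

- what is said of target includes crystals
- crystals is a solid; its amount is given per volume of the solution
- what is added takes up no volume worth counting
- steps thought possible: starting material + free catalyst -> free catalyst + open intermediate; second catalyst + open intermediate <-> catalyst intermediate; coupling partner + catalyst intermediate -> second catalyst + target; coupling partner -> decomposition product; target + free catalyst <-> isomer of the product + free catalyst; crystals <-> target
- "the catalyst" is free catalyst with its forms; second catalyst is a second catalyst

Free catalyst opens the starting material, second catalyst and coupling partner carry the open intermediate on to target, and free catalyst can also turn target into its isomer and back.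

*What does birch do after its peak?* Target reads 21.0% at 6.00 h, 12.0% at 30.0 h and 13.1% at 72.0 h. It falls and then nearly stops, which looks like the reversible step between target and isomer coming to balance: thermodynamic control.

*What do you carry away from that?* The end split, 13.1%: the fraction [target]/([target] + [isomer of the product]) once that balance stands, read from the last birch reading with the whole charge counted as target or isomer.

*And if the whole charge isn't there yet?* That is the weak spot: the split is then higher than this. So I solve both ends and join them: at the early end I ask how much product has formed, at the late end how it is split, and late target is the split times that product.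

*What would it take to gain 2 percentage points at this split?* Product would have to grow by 15.3% of the charge. The last birch rise of 1.1 points, itself close to the scatter, corresponds to 8.40%, less than that.

*Your commitment?* About 13.1% at the asked time. Waiting and more free catalyst leave the split alone, and I expect little from north. Heat is the option that can move the split itself, so I pick south-west, though cedar, at another temperature, is still rising at its last reading and gives me no end split there.

The forecast gave 12.9% now, 14% after east, 14.5% after north-west, and chose north, on the ground that “Fresh partner could make new product”, so on the choice we differ.

The flask gives 12.6% now, 12.7% after east and 12.7% after north-west, and the best option is south-west, a gain of 14 points. At 72.0 h the flask still holds 2.49% as open intermediate beside 85.0% of isomer. The end split on that remainder comes to 0.33 points, and north gains 0.27 points.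

    starting material + free catalyst → free catalyst + open intermediate (k = 7300 M⁻¹ h⁻¹, Ea = 40.0 kJ mol⁻¹)
    second catalyst + open intermediate ⇌ catalyst intermediate (K = 0.120 M⁻¹, k = 55.0 M⁻¹ h⁻¹, Ea = 50.0 kJ mol⁻¹, ΔH = −38.0 kJ mol⁻¹)
    coupling partner + catalyst intermediate → second catalyst + target (k = 3800 M⁻¹ h⁻¹, Ea = 42.0 kJ mol⁻¹)
    coupling partner → decomposition product (k = 5.00 × 10⁻⁴ h⁻¹, Ea = 114 kJ mol⁻¹)
    target + free catalyst ⇌ isomer of the product + free catalyst, rate k5*[free catalyst]*[target] forward; the back reaction follows from the equilibrium constant (K = 6.80, k = 2700 M⁻¹ h⁻¹, Ea = 37.0 kJ mol⁻¹, ΔH = −30.0 kJ mol⁻¹)
    crystals ⇌ target, rate k6*(cs6 - [target]) while solid is left; crystals form when [target] > cs6 (solubility = 0.0610 M, k = 3.80 h⁻¹)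
    (constants at 25 °C)

Take the neighbour charged with 0.250 equiv of coupling partner: the end split on that fraction of the charge gives 3.27% target. The computed flask holds 3.20% target and 21.8% isomer, with coupling partner, the limiting reagent there, down to 0% and 74.9% left as open intermediate.

The data are simulated with made-up constants; scatter was added.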